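**Plan**

- The retrosynthesis first removes the three benzyl ethers, then cuts the aryl–C(=O) bond of the isovaleryl group on ring B (Friedel–Crafts).
- In each of rings A and C the OMe carbon sits between the C-methyl carbon and the isovaleryl-bearing carbon, and the CH2 bridge sits on the carbon between the two C–OH. Cutting the C(CH3)–C(OCH3) bond and the C(OH)–C(acyl) bond in both rings gives a ring B core carrying two 2-substituted 4-methyl 1-methoxy-1,3-bis(silyloxy)dienes and two molecules of MeO–C≡C–CO–CH2CH(CH3)2. The diene supplies four ring carbons (both OH, the bridge, the methyl); the ynone supplies the OMe carbon and the acyl carbon already in the right order.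
- The bis(diene) goes back by desilylation to a bis(β-keto ester), whose two ArCH2–CH bonds lead to tribenzylated diformylphloroglucinol and methyl 3-oxopentanoate. The ynone goes back to trichloroethylene, methanol and the Weinreb amide of isovaleric acid.
- Forward: ring B is elaborated from phloroglucinol, rings A and C are closed together in one twofold cycloaromatization, then ring B is acylated and the benzyl ethers are removed.
- Stereochemistry: the target has no stereocentre. Only the (3Z) geometry of the diene termini matters, and it is set by kinetic γ-deprotonation.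

Key step: step 9

Remark: alkene geometries and transient sp3 centres that are erased on reduction or aromatisation are left unspecified in the structures; only the (3Z) diene termini are drawn.

**Step 1**
Reactants: 1 phloroglucinol
Product: 3 2,4,6-trihydroxybenzene-1,3-dicarbaldehyde, via bis(iminium) salt 2 (not isolated)
Conditions: POCl3 (2.5 equiv), DMF (2.5 equiv), dioxane, 0 °C → rt; then ice/H2O
Reagents that add atoms: N,N-dimethylformamide CN(C)C=O; water O
Why: Vilsmeier–Haack formylation: the chloroiminium ion from DMF and POCl3 attacks the highly nucleophilic phloroglucinol ring twice, the third position being deactivated by the two iminium groups, and aqueous work-up hydrolyses bis(iminium) salt 2 to the dialdehyde.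

**Step 2**
Reactants: 3 2,4,6-trihydroxybenzene-1,3-dicarbaldehyde
Product: 4 2,4,6-tris(benzyloxy)benzene-1,3-dicarbaldehyde
Conditions: BnBr (3.6 equiv), K2CO3, DMF, 60 °C
Reagents that add atoms: benzyl bromide BrCc1ccccc1
Why: Williamson ether synthesis: the three phenols are vinylogous carboxylic acids that K2CO3 deprotonates fully, and in DMF the delocalised phenoxides should be benzylated on oxygen because the remaining ring carbon is deactivated by two formyl groups.

**Step 3**
Reactants: 4 2,4,6-tris(benzyloxy)benzene-1,3-dicarbaldehyde; 5 methyl 3-oxopentanoate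
Product: 6 dimethyl 2,2'-{[2,4,6-tris(benzyloxy)-1,3-phenylene]di(methanylylidene)}bis(3-oxopentanoate), mixture of alkene isomers
Conditions: 5 (2.4 equiv), piperidine (cat.), AcOH (cat.), toluene, reflux, Dean–Stark
Reagents that add atoms: none
Why: Knoevenagel condensation under piperidinium acetate catalysis with azeotropic removal of water should convert both aldehydes, which cannot divert to coumarins because the ortho oxygens are benzylated; the alkene geometry is irrelevant since both double bonds are reduced next.

**Step 4**
Reactants: 6 bis(alkylidene β-keto ester)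
Product: 7 dimethyl 2,2'-{[2,4,6-tris(benzyloxy)-1,3-phenylene]bis(methylene)}bis(3-oxopentanoate), mixture of diastereomers
Conditions: Hantzsch ester (diethyl 2,6-dimethyl-1,4-dihydropyridine-3,5-dicarboxylate, 2.4 equiv), SiO2, toluene, 80 °C, dark
Reagents that add atoms: none
Why: Conjugate transfer hydrogenation of the doubly activated alkylidene β-keto ester by the Hantzsch ester leaves ketones, esters and benzyl ethers untouched, and the two new α-stereocentres are not controlled because they are epimerisable and become sp2 in step 5.

**Step 5**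
Reactants: 7 bis(β-keto ester)
Product: 8 dimethyl 2,2'-{[2,4,6-tris(benzyloxy)-1,3-phenylene]bis(methylene)}bis[3-(trimethylsilyloxy)pent-2-enoate]
Conditions: Me3SiCl (3 equiv), Et3N (3.2 equiv), toluene, rt, 48–72 h; filtration under argon, used crude
Reagents that add atoms: chlorotrimethylsilane C[Si](C)(C)Cl
Why: Soft enolisation and O-silylation of a 2-substituted β-keto ester with Et3N/Me3SiCl is the standard first stage of Chan-diene synthesis and should give the β-silyloxy enoate on both arms.

**Step 6**
Reactants: 8 bis(β-silyloxy enoate)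
Product: 9 1,3,5-tris(benzyloxy)-2,4-bis{(3Z)-2-[methoxy(trimethylsilyloxy)methylidene]-3-(trimethylsilyloxy)pent-3-en-1-yl}benzene
Conditions: LiN(i-Pr)2 (2.6 equiv), THF, −78 °C, 1 h; Me3SiCl (3 equiv), −78 → 20 °C; evaporation, hexane, filtration under argon, used at once
Reagents that add atoms: chlorotrimethylsilane C[Si](C)(C)Cl
Why: Kinetic γ-deprotonation of each β-silyloxy enoate by LiN(i-Pr)2 gives an extended ester dienolate that is trapped on oxygen by Me3SiCl (second stage of the Chan-diene synthesis), allylic strain against the C2 substituent placing the terminal methyl cis to the silyloxy group, that is (3Z).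

**Step 7**
Reactants: 10 isovaleryl chloride
Product: 11 N-methoxy-N,3-dimethylbutanamide
Conditions: MeNHOMe·HCl (1.1 equiv), Et3N (2.2 equiv), CH2Cl2, 0 °C → rt
Reagents that add atoms: N,O-dimethylhydroxylamine hydrochloride CNOC.Cl
Why: Nucleophilic acyl substitution of the acid chloride by N,O-dimethylhydroxylamine (Weinreb amide formation) is fast and clean at 0 °C.

**Step 8**
Reactants: 12 trichloroethylene; 11 N-methoxy-N,3-dimethylbutanamide
Product: 15 1-methoxy-5-methylhex-1-yn-3-one, via (E)-1,2-dichloro-1-methoxyethene 13 (not isolated), via lithium methoxyacetylide 14 (not isolated)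
Conditions: KH, MeOH (1 equiv), THF, 0 °C; 12, −50 → 20 °C; n-BuLi (2.1 equiv), −78 → −40 °C; 11, −78 → 0 °C; cold sat. aq NH4Cl
Reagents that add atoms: methanol CO
Why: Greene-type ynol ether synthesis (methoxide adds to the dichloroacetylene formed by dehydrochlorination of 12 to give 13, which n-BuLi converts by elimination and lithium–chlorine exchange into acetylide 14) followed by Weinreb ketone synthesis, in which the chelated tetrahedral adduct prevents a second addition.

**Step 9**
Reactants: 9 bis(diene); 15 1-methoxy-5-methylhex-1-yn-3-one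
Product: 17 1,3,5-tris(benzyloxy)-2,4-bis{[2,6-dihydroxy-4-methoxy-3-methyl-5-(3-methylbutanoyl)phenyl]methyl}benzene, via twofold cycloadduct 16 (not isolated)
Conditions: 15 (3 equiv), toluene, 0 → 60 °C, argon; then 0.5 M HCl, THF, 0 → 20 °C
Reagents that add atoms: none
Why: Proposed new method: each electron-rich diene of 9 should attack, through C4 (the CH carrying the future C-methyl), the methoxy-bearing β-carbon of the push–pull ynone 15 while the ketene acetal carbon C1 bonds to the α-carbon, either as an asynchronous normal-demand [4+2] cycloaddition or as a Mukaiyama–Michael addition followed by 6-exo-trig closure of the allenyl silyl ether onto the ester-level carbon, both paths converging on cyclohexa-1,4-diene 16. The closest known reaction type is the Diels–Alder or Michael–Claisen cycloaromatization of 1-methoxy-1,3-bis(trimethylsilyloxy)dienes with alkynones and alkynoates to resorcinols, which has not been run twice on one substrate or with a 3-alkoxy ynone. Rings A and C are each closed as six-membered carbocycles in this [4+2] (or Michael/6-exo-trig) mode and become aromatic when acid collapses the methyl silyl ketal with loss of methanol, the dienone tautomerises through the C4 hydrogen and the silyl ethers are hydrolysed. No stereocentre survives, so the sp3 centres of 16 need no control. The step needs head-to-tail regiochemistry, secured by pairing the largest HOMO coefficient (C4) with the carbonyl-polarised β-carbon of 15, and it needs the ketal to shed methanol and not silanol, secured because Si–O cleavage to the hemiketal precedes expulsion of methanol. Ring B is inert as its tribenzyl ether, and the (3Z) geometry keeps the methyl group outside the s-cis diene.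

**Step 10**
Reactants: 17 key-step product; 18 isovaleric acid (3-methylbutanoic acid)
Product: 20 1-{2,4,6-tris(benzyloxy)-3,5-bis{[2,6-dihydroxy-4-methoxy-3-methyl-5-(3-methylbutanoyl)phenyl]methyl}phenyl}-3-methylbutan-1-one, via tetra-O-isovalerate 19 (not isolated)
Conditions: 18 (8 equiv) and (CF3CO)2O (7 equiv) premixed, CH2Cl2, 0 °C; then 17, 0 → 20 °C; evaporation; K2CO3 (cat.), MeOH, 20 °C, argon
Reagents that add atoms: none
Why: Friedel–Crafts acylation by the acyl trifluoroacetate formed in the flask should take place at the only unsubstituted aromatic carbon, which three alkoxy and two alkyl groups make the most nucleophilic site, while the phenols of rings A and C are esterified to 19 (less fully esterified congeners converge) and then freed by base-catalysed transesterification with methanol, ring B staying benzylated so that the methylene bridges do not scramble.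

**Step 11**
Reactants: 20 tribenzyl ether of the target
Product: 21 CNP0158539.0 (target)
Conditions: H2 (1 atm), 10% Pd/C, EtOAc–MeOH, 20 °C
Reagents that add atoms: none
Why: Catalytic hydrogenolysis of benzyl aryl ethers over Pd/C is reliable, and the chelated aryl ketones, the aryl methyl ethers and the diarylmethane bridges are inert under one atmosphere of hydrogen at room temperature.

**Compound list**

1 | phloroglucinol (benzene-1,3,5-triol) | Oc1cc(O)cc(O)c1 | starting material
2 | bis(iminium) salt, N,N'-[(2,4,6-trihydroxy-1,3-phenylene)dimethylidyne]bis(N-methylmethanaminium) dichloride | C[N+](C)=Cc1c(O)cc(O)c(C=[N+](C)C)c1O.[Cl-].[Cl-] | intermediate (not isolated)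
3 | 2,4,6-trihydroxybenzene-1,3-dicarbaldehyde | O=Cc1c(O)cc(O)c(C=O)c1O | intermediate
4 | 2,4,6-tris(benzyloxy)benzene-1,3-dicarbaldehyde | O=Cc1c(OCc2ccccc2)cc(OCc2ccccc2)c(C=O)c1OCc1ccccc1 | intermediate
5 | methyl 3-oxopentanoate | CCC(=O)CC(=O)OC | starting material
6 | dimethyl 2,2'-{[2,4,6-tris(benzyloxy)-1,3-phenylene]di(methanylylidene)}bis(3-oxopentanoate), alkene isomers unspecified | CCC(=O)C(=Cc1c(OCc2ccccc2)cc(OCc2ccccc2)c(C=C(C(=O)CC)C(=O)OC)c1OCc1ccccc1)C(=O)OC | intermediate
7 | dimethyl 2,2'-{[2,4,6-tris(benzyloxy)-1,3-phenylene]bis(methylene)}bis(3-oxopentanoate), diastereomer mixture | CCC(=O)C(Cc1c(OCc2ccccc2)cc(OCc2ccccc2)c(CC(C(=O)CC)C(=O)OC)c1OCc1ccccc1)C(=O)OC | intermediate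
8 | dimethyl 2,2'-{[2,4,6-tris(benzyloxy)-1,3-phenylene]bis(methylene)}bis[3-(trimethylsilyloxy)pent-2-enoate], enol ether geometry unspecified | CCC(O[Si](C)(C)C)=C(Cc1c(OCc2ccccc2)cc(OCc2ccccc2)c(CC(C(=O)OC)=C(CC)O[Si](C)(C)C)c1OCc1ccccc1)C(=O)OC | intermediate
9 | 1,3,5-tris(benzyloxy)-2,4-bis{(3Z)-2-[methoxy(trimethylsilyloxy)methylidene]-3-(trimethylsilyloxy)pent-3-en-1-yl}benzene, ketene acetal geometry unspecified | C/C=C(O[Si](C)(C)C)/C(Cc1c(OCc2ccccc2)cc(OCc2ccccc2)c(CC(=C(OC)O[Si](C)(C)C)/C(O[Si](C)(C)C)=C/C)c1OCc1ccccc1)=C(OC)O[Si](C)(C)C | intermediate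
10 | isovaleryl chloride (3-methylbutanoyl chloride) | CC(C)CC(Cl)=O | starting material
11 | N-methoxy-N,3-dimethylbutanamide | CON(C)C(=O)CC(C)C | intermediate
12 | trichloroethylene | ClC=C(Cl)Cl | starting material
13 | (E)-1,2-dichloro-1-methoxyethene | CO/C(Cl)=C\Cl | intermediate (not isolated)
14 | lithium methoxyacetylide | [Li]C#COC | intermediate (not isolated)
15 | 1-methoxy-5-methylhex-1-yn-3-one | COC#CC(=O)CC(C)C | intermediate
16 | twofold cycloadduct: ring B tribenzyl ether carrying two CH2-linked cyclohexa-1,4-dienes, each with a methyl trimethylsilyl ketal carbon, a silyl enol ether, an sp3 CH(CH3) and a β-methoxy enone bearing the isovaleryl group; diastereomer mixture | COC1(O[Si](C)(C)C)C(Cc2c(OCc3ccccc3)cc(OCc3ccccc3)c(CC3=C(O[Si](C)(C)C)C(C)C(OC)=C(C(=O)CC(C)C)C3(OC)O[Si](C)(C)C)c2OCc2ccccc2)=C(O[Si](C)(C)C)C(C)C(OC)=C1C(=O)CC(C)C | intermediate (not isolated)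
17 | 1,3,5-tris(benzyloxy)-2,4-bis{[2,6-dihydroxy-4-methoxy-3-methyl-5-(3-methylbutanoyl)phenyl]methyl}benzene | COc1c(C)c(O)c(Cc2c(OCc3ccccc3)cc(OCc3ccccc3)c(Cc3c(O)c(C)c(OC)c(C(=O)CC(C)C)c3O)c2OCc2ccccc2)c(O)c1C(=O)CC(C)C | intermediate
18 | isovaleric acid (3-methylbutanoic acid) | CC(C)CC(=O)O | starting material
19 | tetra-O-isovalerate of 20 (ring B C-acylated, all four phenols of rings A and C esterified) | COc1c(C)c(OC(=O)CC(C)C)c(Cc2c(OCc3ccccc3)c(C(=O)CC(C)C)c(OCc3ccccc3)c(Cc3c(OC(=O)CC(C)C)c(C)c(OC)c(C(=O)CC(C)C)c3OC(=O)CC(C)C)c2OCc2ccccc2)c(OC(=O)CC(C)C)c1C(=O)CC(C)C | intermediate (not isolated)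
20 | 1-{2,4,6-tris(benzyloxy)-3,5-bis{[2,6-dihydroxy-4-methoxy-3-methyl-5-(3-methylbutanoyl)phenyl]methyl}phenyl}-3-methylbutan-1-one | COc1c(C)c(O)c(Cc2c(OCc3ccccc3)c(C(=O)CC(C)C)c(OCc3ccccc3)c(Cc3c(O)c(C)c(OC)c(C(=O)CC(C)C)c3O)c2OCc2ccccc2)c(O)c1C(=O)CC(C)C | intermediate
21 | CNP0158539.0, 1-{2,4,6-trihydroxy-3,5-bis{[2,6-dihydroxy-4-methoxy-3-methyl-5-(3-methylbutanoyl)phenyl]methyl}phenyl}-3-methylbutan-1-one | COc1c(C)c(O)c(Cc2c(O)c(Cc3c(O)c(C)c(OC)c(C(=O)CC(C)C)c3O)c(O)c(C(=O)CC(C)C)c2O)c(O)c1C(=O)CC(C)C | target

**Step count and risks**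

Total step count: 11. Longest linear sequence: 9 steps (steps 1–6, 9, 10, 11); steps 7 and 8 form the ynone branch.

Steps most likely to fail:

1. Step 9. The push–pull ynone may react so slowly that silyl migration or hydrolysis of the bis(diene) outruns C–C bond formation, the second annulation may stall after the first, or the silyl ketal may collapse the wrong way and misplace a methyl ether. The fallback uses known chemistry: acid-catalysed Friedel–Crafts benzylation of a preformed acylphloroglucinol, the classical route to methylene-bridged phloroglucinols. It sets out from dialdehyde 4, which NaBH4 in THF–MeOH should reduce to [2,4,6-tris(benzyloxy)-1,3-phenylene]dimethanol F1. In parallel, commercial 2,4,6-trihydroxytoluene would be C-acylated with isovaleryl chloride 10 (AlCl3, nitrobenzene) to 3-methyl-1-(2,4,6-trihydroxy-3-methylphenyl)butan-1-one F2. Chloromethyl methyl ether and i-Pr2NEt should protect the unchelated 4-OH and the less hindered 6-OH to give 1-[2-hydroxy-4,6-bis(methoxymethoxy)-3-methylphenyl]-3-methylbutan-1-one F3. The remaining hindered, chelated 2-OH would be methylated (MeI, K2CO3, acetone, reflux) to 1-[2-methoxy-4,6-bis(methoxymethoxy)-3-methylphenyl]-3-methylbutan-1-one F4. HCl in MeOH would then release 1-(4,6-dihydroxy-2-methoxy-3-methylphenyl)-3-methylbutan-1-one F5. Two equivalents of F5 with F1 and catalytic p-toluenesulfonic acid in CH2Cl2 at 0 °C should alkylate the one free ring carbon of F5 (between its two OH groups). The fallback comes back to the route at 17.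

2. Step 10. The two flanking benzyloxy groups may shield the last ring B carbon so that C-acylation stays incomplete, while the trifluoroacetic acid set free starts to cleave benzyl ethers or to protonate ring B at the bridge carbons and break the methylene links. The fallback sets out from 17 and reverses the order. Hydrogenolysis (H2, Pd/C, EtOAc–MeOH) would give 2,4-bis{[2,6-dihydroxy-4-methoxy-3-methyl-5-(3-methylbutanoyl)phenyl]methyl}benzene-1,3,5-triol F6, in which ring B is a free, far more nucleophilic phloroglucinol. A Houben–Hoesch reaction with 3-methylbutanenitrile (ZnCl2, HCl gas, Et2O, 0 °C) should acylate only the free ring B carbon, without O-acylation, to give the ketiminium chloride F7. Warming in water would hydrolyse it, and the fallback comes back to the route at target 21.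

3. Step 8. The N-methoxy-N-methylamide set free on quench, or water, may add to the β-carbon of the newly formed push–pull ynone, or the tetrahedral adduct may form incompletely from the cold acetylide solution. The fallback sets out from lithium methoxyacetylide 14, generated as in step 8. Addition to commercial 3-methylbutanal at −78 °C would give racemic 1-methoxy-5-methylhex-1-yn-3-ol F8. Oxidation with activated MnO2 in CH2Cl2 under neutral conditions, which avoids Meyer–Schuster rearrangement, comes back to the route at ynone 15.

**Further compounds**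

F1 | step 9 | [2,4,6-tris(benzyloxy)-1,3-phenylene]dimethanol | OCc1c(OCc2ccccc2)cc(OCc2ccccc2)c(CO)c1OCc1ccccc1
F2 | step 9 | 3-methyl-1-(2,4,6-trihydroxy-3-methylphenyl)butan-1-one | CC(C)CC(=O)c1c(O)cc(O)c(C)c1O
F3 | step 9 | 1-[2-hydroxy-4,6-bis(methoxymethoxy)-3-methylphenyl]-3-methylbutan-1-one | CC(C)CC(=O)c1c(OCOC)cc(OCOC)c(C)c1O
F4 | step 9 | 1-[2-methoxy-4,6-bis(methoxymethoxy)-3-methylphenyl]-3-methylbutan-1-one | CC(C)CC(=O)c1c(OCOC)cc(OCOC)c(C)c1OC
F5 | step 9 | 1-(4,6-dihydroxy-2-methoxy-3-methylphenyl)-3-methylbutan-1-one | CC(C)CC(=O)c1c(O)cc(O)c(C)c1OC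
F6 | step 10 | 2,4-bis{[2,6-dihydroxy-4-methoxy-3-methyl-5-(3-methylbutanoyl)phenyl]methyl}benzene-1,3,5-triol | COc1c(C)c(O)c(Cc2c(O)cc(O)c(Cc3c(O)c(C)c(OC)c(C(=O)CC(C)C)c3O)c2O)c(O)c1C(=O)CC(C)C
F7 | step 10 | ketiminium chloride of the target (ring B C(=NH2+) in place of C=O) | COc1c(C)c(O)c(Cc2c(O)c(Cc3c(O)c(C)c(OC)c(C(=O)CC(C)C)c3O)c(O)c(C(=[NH2+])CC(C)C)c2O)c(O)c1C(=O)CC(C)C.[Cl-]
F8 | step 8 | 1-methoxy-5-methylhex-1-yn-3-ol (racemic) | COC#CC(O)CC(C)C
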